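## Retrosynthetic overview

1. Target 33 ⇐ acetonide 32 ⇐ E-enol ester by copper-catalysed C–O coupling of E-alkenylboronate 30 with 3-methylbut-2-enoic acid; the boronate comes from an E-iodoalkene (Takai) and that from an aldehyde.
2. α-Hydroxymethyl enone ⇐ Morita–Baylis–Hillman reaction; the seven-membered ring (the only ring, closed at step 14) ⇐ ring-closing metathesis of an allyl ketone onto an E-propenyl group, then conjugation.
3. Allyl ketone and 2-oxopropyl arm ⇐ Weinreb amide: enolate alkylation with a masked acetonyl bromide, then allyl Grignard addition.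
4. Key bond, quaternary C–CH (ring C5–C6) ⇐ Ireland–Claisen rearrangement of Z-allylic ester 14; the (S)-carbinol bought as (S)-but-3-yn-2-ol relays its chirality to both new centres and ends as the propenyl CH.
5. Allylic alcohol 12 ⇐ B-alkyl Suzuki coupling of Z-iodoalkene 9 with iodide 4, which carries the diol stereocentre from (S)-α-hydroxy-γ-butyrolactone.

Assumption: compounds 1, 5, 13, 31, 3-bromo-2-methoxyprop-1-ene and B-methoxy-9-borabicyclo[3.3.1]nonane are taken as purchasable; "Diox" stands for (4S)-2,2,5,5-tetramethyl-1,3-dioxolan-4-yl.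

## Route

Step 1
Reactants: 1 (S)-3-hydroxyoxolan-2-one
Product: 2 (3S)-4-methylpentane-1,3,4-triol
Conditions: MeMgBr (4 equiv), THF, 0 °C to rt; aq NH4Cl
Reagents that add atoms: methylmagnesium bromide C[Mg]Br
Why: Double Grignard addition to the lactone carbonyl builds the tertiary carbinol while the existing carbinol stereocentre, held as its alkoxide, is not touched.

Step 2
Reactants: 2 (3S)-4-methylpentane-1,3,4-triol
Product: 3 2-(Diox)ethan-1-ol
Conditions: Me2C(OMe)2, pyridinium p-toluenesulfonate (cat.), acetone, rt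
Reagents that add atoms: 2,2-dimethoxypropane COC(C)(C)OC
Why: Thermodynamic acetalisation closes the five-membered dioxolane across the vicinal secondary/tertiary diol and leaves the primary OH free.

Step 3
Reactants: 3 2-(Diox)ethan-1-ol
Product: 4 (4S)-4-(2-iodoethyl)-2,2,5,5-tetramethyl-1,3-dioxolane
Conditions: I2, PPh3, imidazole, CH2Cl2, 0 °C to rt
Reagents that add atoms: iodine II
Why: Appel-type (Garegg–Samuelsson) iodination is an SN2 displacement at the primary carbon, remote from the stereocentre.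

Step 4
Reactants: 5 (S)-but-3-yn-2-ol
Product: 7 (S)-pent-3-yn-2-ol, via dilithio alkynolate 6 (not isolated)
Conditions: n-BuLi (2.1 equiv), THF/DMPU, −78 to −20 °C; MeI (1.0 equiv); H2O
Reagents that add atoms: iodomethane CI
Why: Alkylation of the dianion takes place at the more nucleophilic acetylide carbon, so the carbinol centre is unchanged.

Step 5
Reactants: 7 (S)-pent-3-yn-2-ol
Product: 9 (2S,3Z)-4-iodopent-3-en-2-ol, via cyclic alkenylaluminate 8 (not isolated)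
Conditions: NaAlH2(OCH2CH2OMe)2 (1.3 equiv), THF, 0 °C to rt; I2, −78 to 0 °C; H2O
Reagents that add atoms: iodine II
Why: Hydroxyl-directed trans-hydroalumination puts aluminium on the distal alkyne carbon inside a five-membered aluminate, and iodinolysis with retention gives the Z-iodoalkene (iodine cis to the carbinol carbon).

Step 6
Reactants: 4 (4S)-4-(2-iodoethyl)-2,2,5,5-tetramethyl-1,3-dioxolane; 9 (2S,3Z)-4-iodopent-3-en-2-ol
Product: 12 (2S,3Z)-4-methyl-6-(Diox)hex-3-en-2-ol, via alkyllithium 10 (not isolated), via lithium alkylborinate 11 (not isolated)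
Conditions: 4, t-BuLi (2.1 equiv), Et2O, −78 °C; B-methoxy-9-BBN, THF, −78 °C to rt; then 9, PdCl2(dppf) (5 mol%), aq K3PO4, DMF, rt
Reagents that add atoms: none
Why: B-alkyl Suzuki–Miyaura coupling proceeds with retention at the alkene, so the side chain ends cis to the carbinol carbon (Z), and the free OH is tolerated.

Step 7
Reactants: 12 (2S,3Z)-4-methyl-6-(Diox)hex-3-en-2-ol; 13 4-[methoxy(methyl)amino]-4-oxobutanoic acid
Product: 14 (2S,3Z)-4-methyl-6-(Diox)hex-3-en-2-yl 4-[methoxy(methyl)amino]-4-oxobutanoate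
Conditions: DCC, DMAP (cat.), CH2Cl2, 0 °C to rt
Reagents that add atoms: none
Why: Steglich esterification acylates the secondary allylic alcohol on oxygen with retention of configuration and alkene geometry.

Step 8
Reactants: 14 (2S,3Z)-4-methyl-6-(Diox)hex-3-en-2-yl 4-[methoxy(methyl)amino]-4-oxobutanoate
Product: 18 (2S,3S,4E)-2-{2-[methoxy(methyl)amino]-2-oxoethyl}-3-methyl-3-[2-(Diox)ethyl]hex-4-enoic acid, via lithium ester enolate 15 (not isolated), via TBS ketene acetal 16 (not isolated), via TBS ester 17 (not isolated)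
Conditions: LDA (1.15 equiv), THF/DMPU (3:1), −78 °C; TBSCl, −78 °C to rt, then 45 °C; AcOH/H2O/THF, rt
Reagents that add atoms: none
Why: Ireland–Claisen rearrangement ([3,3]-sigmatropic) through a chair transition state with the carbinol methyl equatorial: the (S)-carbinol, the Z-alkene (side chain axial) and the Z-silyl ketene acetal formed in THF/DMPU together set the quaternary carbon and its CH neighbour as drawn and give the E-propenyl group.

Step 9
Reactants: 18 (2S,3S,4E)-2-{2-[methoxy(methyl)amino]-2-oxoethyl}-3-methyl-3-[2-(Diox)ethyl]hex-4-enoic acid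
Product: 20 (3S,4S,5E)-3-(hydroxymethyl)-N-methoxy-N,4-dimethyl-4-[2-(Diox)ethyl]hept-5-enamide, via acyl imidazolide 19 (not isolated)
Conditions: 1,1'-carbonyldiimidazole, THF, rt; NaBH4, H2O, 0 °C
Reagents that add atoms: none
Why: Borohydride reduces only the activated carboxyl group (acyl imidazolide), leaving the Weinreb amide, the alkene and the α-stereocentre untouched.

Step 10
Reactants: 20 (3S,4S,5E)-3-(hydroxymethyl)-N-methoxy-N,4-dimethyl-4-[2-(Diox)ethyl]hept-5-enamide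
Product: 21 (3S,4S,5E)-3-formyl-N-methoxy-N,4-dimethyl-4-[2-(Diox)ethyl]hept-5-enamide
Conditions: Dess–Martin periodinane, CH2Cl2, 0 °C to rt
Reagents that add atoms: none
Why: Dess–Martin oxidation under neutral conditions gives the α-branched aldehyde without epimerisation.

Step 11
Reactants: 21 (3S,4S,5E)-3-formyl-N-methoxy-N,4-dimethyl-4-[2-(Diox)ethyl]hept-5-enamide
Product: 22 (3R,4S,5E)-3-[(E)-2-iodoethenyl]-N-methoxy-N,4-dimethyl-4-[2-(Diox)ethyl]hept-5-enamide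
Conditions: CrCl2 (6 equiv), CHI3 (2 equiv), THF/dioxane, 0 °C to rt
Reagents that add atoms: iodoform IC(I)I
Why: Takai olefination: the geminal dichromium reagent adds to the aldehyde and eliminates to the E-iodoalkene under non-basic conditions, so the adjacent stereocentre is kept (the descriptor changes only through priorities).

Step 12
Reactants: 22 (3R,4S,5E)-3-[(E)-2-iodoethenyl]-N-methoxy-N,4-dimethyl-4-[2-(Diox)ethyl]hept-5-enamide
Product: 24 (3R,4S,5E)-3-[(E)-2-iodoethenyl]-N-methoxy-2-(2-methoxyprop-2-en-1-yl)-N,4-dimethyl-4-[2-(Diox)ethyl]hept-5-enamide (C2 epimers), via lithium amide enolate 23 (not isolated)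
Conditions: LDA (1.1 equiv), THF, −78 °C; 3-bromo-2-methoxyprop-1-ene, −78 to −40 °C
Reagents that add atoms: 3-bromo-2-methoxyprop-1-ene COC(=C)CBr
Why: Enolate alkylation of the Weinreb amide with a masked acetonyl bromide; the new α-centre forms as an epimer mixture that is set later by equilibration (step 15).

Step 13
Reactants: 24 (3R,4S,5E)-3-[(E)-2-iodoethenyl]-N-methoxy-2-(2-methoxyprop-2-en-1-yl)-N,4-dimethyl-4-[2-(Diox)ethyl]hept-5-enamide (C2 epimers)
Product: 26 (6R,7S,8E)-6-[(E)-2-iodoethenyl]-7-methyl-5-(2-oxopropyl)-7-[2-(Diox)ethyl]deca-1,8-dien-4-one (C5 epimers), via magnesium hemiaminalate 25 (not isolated)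
Conditions: CH2=CHCH2MgBr (1.5 equiv), THF, −78 to 0 °C; 0.5 M aq HCl, 0 °C, 20 min
Reagents that add atoms: allylmagnesium bromide C=CC[Mg]Br; water O
Why: Weinreb ketone synthesis, in which the chelated tetrahedral adduct stops at single addition, and the acidic work-up also hydrolyses the enol ether to the methyl ketone.

Step 14
Reactants: 26 (6R,7S,8E)-6-[(E)-2-iodoethenyl]-7-methyl-5-(2-oxopropyl)-7-[2-(Diox)ethyl]deca-1,8-dien-4-one (C5 epimers)
Product: 27 (5S,6R)-6-[(E)-2-iodoethenyl]-5-methyl-7-(2-oxopropyl)-5-[2-(Diox)ethyl]cyclohept-3-en-1-one (C7 epimers)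
Conditions: second-generation Grubbs catalyst (10 mol%), 1,4-benzoquinone (20 mol%), CH2Cl2 (2 mM), 40 °C
Reagents that add atoms: none
Why: Ring-closing metathesis starts at the terminal allyl alkene and closes onto the propenyl group with loss of propene to give the seven-membered ring; the iodoalkene is expected to stay out and no stereocentre is involved.

Step 15
Reactants: 27 (5S,6R)-6-[(E)-2-iodoethenyl]-5-methyl-7-(2-oxopropyl)-5-[2-(Diox)ethyl]cyclohept-3-en-1-one (C7 epimers)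
Product: 29 (5S,6R,7S)-2-(hydroxymethyl)-6-[(E)-2-iodoethenyl]-5-methyl-7-(2-oxopropyl)-5-[2-(Diox)ethyl]cyclohept-2-en-1-one, via conjugated enone 28 (not isolated)
Conditions: DBU (0.2 equiv), THF, rt; then 37% aq HCHO, imidazole, THF/H2O, rt
Reagents that add atoms: formaldehyde C=O
Why: Base moves the alkene into conjugation and equilibrates the α-carbon to the arrangement expected to be more stable, with the 2-oxopropyl group trans to the neighbouring iodoalkenyl group, and a Morita–Baylis–Hillman reaction then adds formaldehyde at the enone α-carbon.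

Step 16
Reactants: 29 (5S,6R,7S)-2-(hydroxymethyl)-6-[(E)-2-iodoethenyl]-5-methyl-7-(2-oxopropyl)-5-[2-(Diox)ethyl]cyclohept-2-en-1-one
Product: 30 (5S,6S,7S)-2-(hydroxymethyl)-5-methyl-7-(2-oxopropyl)-6-[(E)-2-(4,4,5,5-tetramethyl-1,3,2-dioxaborolan-2-yl)ethenyl]-5-[2-(Diox)ethyl]cyclohept-2-en-1-one
Conditions: B2pin2, PdCl2(PPh3)2 (5 mol%), PPh3, KOPh, toluene, 50 °C
Reagents that add atoms: bis(pinacolato)diboron CC1(C)OB(OC1(C)C)B1OC(C)(C)C(C)(C)O1
Why: Miyaura borylation of the alkenyl iodide proceeds with retention of the E geometry under weakly basic conditions.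

Step 17
Reactants: 30 (5S,6S,7S)-2-(hydroxymethyl)-5-methyl-7-(2-oxopropyl)-6-[(E)-2-(4,4,5,5-tetramethyl-1,3,2-dioxaborolan-2-yl)ethenyl]-5-[2-(Diox)ethyl]cyclohept-2-en-1-one; 31 3-methylbut-2-enoic acid
Product: 32 (E)-2-{(1S,2S,7S)-5-(hydroxymethyl)-2-methyl-6-oxo-7-(2-oxopropyl)-2-[2-(Diox)ethyl]cyclohept-4-en-1-yl}ethenyl 3-methylbut-2-enoate
Conditions: 31 (3 equiv), Cu(OAc)2 (0.3 equiv), DMAP, 4 Å molecular sieves, O2 (1 atm), CH2Cl2, rt to 40 °C
Reagents that add atoms: none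
Why: Chan–Lam–Evans oxidative C–O coupling transfers the alkenyl group from boron to the carboxylate oxygen with retention, giving the E-enol ester without base-induced deconjugation of the acyl part.

Step 18
Reactants: 32 (E)-2-{(1S,2S,7S)-5-(hydroxymethyl)-2-methyl-6-oxo-7-(2-oxopropyl)-2-[2-(Diox)ethyl]cyclohept-4-en-1-yl}ethenyl 3-methylbut-2-enoate
Product: 33 (E)-2-{(1S,2S,7S)-2-[(3S)-3,4-dihydroxy-4-methylpentyl]-5-(hydroxymethyl)-2-methyl-6-oxo-7-(2-oxopropyl)cyclohept-4-en-1-yl}ethenyl 3-methylbut-2-enoate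
Conditions: AcOH/H2O (4:1), 35 °C
Reagents that add atoms: none
Why: Acid-catalysed acetal hydrolysis frees the diol, and the weak acid leaves the enol ester, the enone and all stereocentres untouched.

## Compound list

1 | (S)-3-hydroxyoxolan-2-one [(S)-α-hydroxy-γ-butyrolactone] | O=C1OCC[C@@H]1O | starting material
2 | (3S)-4-methylpentane-1,3,4-triol | OCC[C@H](O)C(C)(C)O | intermediate
3 | 2-[(4S)-2,2,5,5-tetramethyl-1,3-dioxolan-4-yl]ethan-1-ol | OCC[C@H](OC1(C)C)C(C)(C)O1 | intermediate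
4 | (4S)-4-(2-iodoethyl)-2,2,5,5-tetramethyl-1,3-dioxolane | ICC[C@H](OC1(C)C)C(C)(C)O1 | intermediate
5 | (S)-but-3-yn-2-ol | C[C@H](O)C#C | starting material
6 | dilithium salt of 5 (lithium alkoxide, lithium acetylide) | C[C@H](O[Li])C#C[Li] | intermediate
7 | (S)-pent-3-yn-2-ol | C[C@H](O)C#CC | intermediate
8 | sodium (5S)-2,2-bis(2-methoxyethoxy)-3,5-dimethyl-2,5-dihydro-1,2-oxaaluminol-2-uide (cyclic alkenylaluminate) | C[C@@H]1O[Al-](OCCOC)(OCCOC)C(C)=C1.[Na+] | intermediate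
9 | (2S,3Z)-4-iodopent-3-en-2-ol | C[C@H](O)/C=C(\I)C | intermediate
10 | {2-[(4S)-2,2,5,5-tetramethyl-1,3-dioxolan-4-yl]ethyl}lithium | [Li]CC[C@H](OC1(C)C)C(C)(C)O1 | intermediate
11 | lithium 9-methoxy-9-{2-[(4S)-2,2,5,5-tetramethyl-1,3-dioxolan-4-yl]ethyl}-9-borabicyclo[3.3.1]nonan-9-uide | CO[B-]1(CC[C@H](OC2(C)C)C(C)(C)O2)C2CCCC1CCC2.[Li+] | intermediate
12 | (2S,3Z)-4-methyl-6-[(4S)-2,2,5,5-tetramethyl-1,3-dioxolan-4-yl]hex-3-en-2-ol | C[C@H](O)/C=C(\CC[C@H](OC1(C)C)C(C)(C)O1)C | intermediate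
13 | 4-[methoxy(methyl)amino]-4-oxobutanoic acid | CON(C)C(=O)CCC(=O)O | starting material
14 | (2S,3Z)-4-methyl-6-(Diox)hex-3-en-2-yl 4-[methoxy(methyl)amino]-4-oxobutanoate | C[C@H](OC(=O)CCC(=O)N(C)OC)/C=C(\CC[C@H](OC1(C)C)C(C)(C)O1)C | intermediate
15 | lithium enolate of ester 14 (amide chain cis to OLi) | C[C@H](O/C(O[Li])=C/CC(=O)N(C)OC)/C=C(\CC[C@H](OC1(C)C)C(C)(C)O1)C | intermediate
16 | Z-tert-butyldimethylsilyl ketene acetal of ester 14 (amide chain cis to OSi) | C[C@H](O/C(O[Si](C)(C)C(C)(C)C)=C/CC(=O)N(C)OC)/C=C(\CC[C@H](OC1(C)C)C(C)(C)O1)C | intermediate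
17 | tert-butyldimethylsilyl ester of acid 18 | C/C=C/[C@](C)(CC[C@H](OC1(C)C)C(C)(C)O1)[C@H](CC(=O)N(C)OC)C(=O)O[Si](C)(C)C(C)(C)C | intermediate
18 | (2S,3S,4E)-2-{2-[methoxy(methyl)amino]-2-oxoethyl}-3-methyl-3-[2-(Diox)ethyl]hex-4-enoic acid | C/C=C/[C@](C)(CC[C@H](OC1(C)C)C(C)(C)O1)[C@H](CC(=O)N(C)OC)C(=O)O | intermediate
19 | 1-acylimidazole (imidazolide) of acid 18 | C/C=C/[C@](C)(CC[C@H](OC1(C)C)C(C)(C)O1)[C@H](CC(=O)N(C)OC)C(=O)n1ccnc1 | intermediate
20 | (3S,4S,5E)-3-(hydroxymethyl)-N-methoxy-N,4-dimethyl-4-[2-(Diox)ethyl]hept-5-enamide | C/C=C/[C@](C)(CC[C@H](OC1(C)C)C(C)(C)O1)[C@H](CC(=O)N(C)OC)CO | intermediate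
21 | (3S,4S,5E)-3-formyl-N-methoxy-N,4-dimethyl-4-[2-(Diox)ethyl]hept-5-enamide | C/C=C/[C@](C)(CC[C@H](OC1(C)C)C(C)(C)O1)[C@H](CC(=O)N(C)OC)C=O | intermediate
22 | (3R,4S,5E)-3-[(E)-2-iodoethenyl]-N-methoxy-N,4-dimethyl-4-[2-(Diox)ethyl]hept-5-enamide | C/C=C/[C@](C)(CC[C@H](OC1(C)C)C(C)(C)O1)[C@H](CC(=O)N(C)OC)/C=C/I | intermediate
23 | lithium enolate of Weinreb amide 22 | C/C=C/[C@](C)(CC[C@H](OC1(C)C)C(C)(C)O1)[C@H](/C=C(\O[Li])N(C)OC)/C=C/I | intermediate
24 | (3R,4S,5E)-3-[(E)-2-iodoethenyl]-N-methoxy-2-(2-methoxyprop-2-en-1-yl)-N,4-dimethyl-4-[2-(Diox)ethyl]hept-5-enamide (C2 epimers, drawn without configuration at C2) | C/C=C/[C@](C)(CC[C@H](OC1(C)C)C(C)(C)O1)[C@H](C(CC(=C)OC)C(=O)N(C)OC)/C=C/I | intermediate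
25 | bromomagnesium salt of the N-methoxy-N-methyl hemiaminal formed from 24 and the allyl Grignard reagent | C/C=C/[C@](C)(CC[C@H](OC1(C)C)C(C)(C)O1)[C@H](C(CC(=C)OC)C(CC=C)(O[Mg]Br)N(C)OC)/C=C/I | intermediate
26 | (6R,7S,8E)-6-[(E)-2-iodoethenyl]-7-methyl-5-(2-oxopropyl)-7-[2-(Diox)ethyl]deca-1,8-dien-4-one (C5 epimers, drawn without configuration at C5) | C/C=C/[C@](C)(CC[C@H](OC1(C)C)C(C)(C)O1)[C@H](C(CC(C)=O)C(=O)CC=C)/C=C/I | intermediate
27 | (5S,6R)-6-[(E)-2-iodoethenyl]-5-methyl-7-(2-oxopropyl)-5-[2-(Diox)ethyl]cyclohept-3-en-1-one (C7 epimers, drawn without configuration at C7) | CC(=O)CC1C(=O)CC=C[C@](C)(CC[C@H](OC2(C)C)C(C)(C)O2)[C@H]1/C=C/I | intermediate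
28 | (5S,6R,7S)-6-[(E)-2-iodoethenyl]-5-methyl-7-(2-oxopropyl)-5-[2-(Diox)ethyl]cyclohept-2-en-1-one | CC(=O)C[C@@H]1C(=O)C=CC[C@](C)(CC[C@H](OC2(C)C)C(C)(C)O2)[C@H]1/C=C/I | intermediate
29 | (5S,6R,7S)-2-(hydroxymethyl)-6-[(E)-2-iodoethenyl]-5-methyl-7-(2-oxopropyl)-5-[2-(Diox)ethyl]cyclohept-2-en-1-one | CC(=O)C[C@@H]1C(=O)C(CO)=CC[C@](C)(CC[C@H](OC2(C)C)C(C)(C)O2)[C@H]1/C=C/I | intermediate
30 | (5S,6S,7S)-2-(hydroxymethyl)-5-methyl-7-(2-oxopropyl)-6-[(E)-2-(4,4,5,5-tetramethyl-1,3,2-dioxaborolan-2-yl)ethenyl]-5-[2-(Diox)ethyl]cyclohept-2-en-1-one | CC(=O)C[C@@H]1C(=O)C(CO)=CC[C@](C)(CC[C@H](OC2(C)C)C(C)(C)O2)[C@H]1/C=C/B3OC(C)(C)C(C)(C)O3 | intermediate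
31 | 3-methylbut-2-enoic acid | CC(C)=CC(=O)O | starting material
32 | (E)-2-{(1S,2S,7S)-5-(hydroxymethyl)-2-methyl-6-oxo-7-(2-oxopropyl)-2-[2-(Diox)ethyl]cyclohept-4-en-1-yl}ethenyl 3-methylbut-2-enoate | CC(=O)C[C@@H]1C(=O)C(CO)=CC[C@](C)(CC[C@H](OC2(C)C)C(C)(C)O2)[C@H]1/C=C/OC(=O)C=C(C)C | intermediate
33 | (E)-2-{(1S,2S,7S)-2-[(3S)-3,4-dihydroxy-4-methylpentyl]-5-(hydroxymethyl)-2-methyl-6-oxo-7-(2-oxopropyl)cyclohept-4-en-1-yl}ethenyl 3-methylbut-2-enoate | CC(=O)C[C@@H]1C(=O)C(CO)=CC[C@](C)(CC[C@H](O)C(C)(C)O)[C@H]1/C=C/OC(=O)C=C(C)C | target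

## Step count and risks

Total steps: 18. Longest linear sequence: 16 (steps 1–3 and 6–18; steps 4–5 make the second coupling partner).

The three steps most likely to fail:

Step 8 (Ireland–Claisen). The congested quaternary–tertiary bond needs a clean Z-ketene acetal from an ester that also carries a Weinreb amide; poor enolate geometry would erode the diastereomer ratio. The fallback sets out from 4 and comes back at 18, using the complementary E-alkene/E-ketene acetal pairing. (R)-But-3-yn-2-ol (bought; n-BuLi, 2 equiv) is alkylated with 4 to give (2R)-6-(Diox)hex-3-yn-2-ol F1. NaAlH2(OCH2CH2OMe)2 then I2 gives (2R,3Z)-4-iodo-6-(Diox)hex-3-en-2-ol F2. MeZnCl with Pd(PPh3)4 gives (2R,3E)-4-methyl-6-(Diox)hex-3-en-2-ol F3. Esterification with 13 (DCC, DMAP) gives (2R,3E)-4-methyl-6-(Diox)hex-3-en-2-yl 4-[methoxy(methyl)amino]-4-oxobutanoate F4. LDA in THF without DMPU and TBSCl give the kinetic E-tert-butyldimethylsilyl ketene acetal of F4 F5, which rearranges through the same chair to silyl ester 17 and, after work-up, 18.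

Step 14 (ring-closing metathesis). The propenyl partner sits on a quaternary carbon, and the iodoalkene could poison the catalyst or offer a six-membered ring closure. The fallback sets out from 21 and comes back at 27, closing the ring before the iodoalkene exists. Aldehyde 21 is masked (HC(OMe)3, pyridinium p-toluenesulfonate, MeOH) as (3S,4S,5E)-3-(dimethoxymethyl)-N-methoxy-N,4-dimethyl-4-[2-(Diox)ethyl]hept-5-enamide F6. LDA and 3-bromo-2-methoxyprop-1-ene give (3S,4S,5E)-3-(dimethoxymethyl)-N-methoxy-2-(2-methoxyprop-2-en-1-yl)-N,4-dimethyl-4-[2-(Diox)ethyl]hept-5-enamide F7. Allyl Grignard addition with a buffered oxalic acid work-up (enol ether cleaved, dimethyl acetal kept) gives (6S,7S,8E)-6-(dimethoxymethyl)-7-methyl-5-(2-oxopropyl)-7-[2-(Diox)ethyl]deca-1,8-dien-4-one F8. Metathesis with the second-generation Hoveyda–Grubbs catalyst in toluene at 80 °C gives (5S,6S)-6-(dimethoxymethyl)-5-methyl-7-(2-oxopropyl)-5-[2-(Diox)ethyl]cyclohept-3-en-1-one F9. TESOTf/2,4,6-collidine then water frees (1S,2S)-2-methyl-6-oxo-7-(2-oxopropyl)-2-[2-(Diox)ethyl]cyclohept-3-ene-1-carbaldehyde F10, and Takai olefination (CrCl2, CHI3) of this aldehyde gives 27.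

Step 17 (Chan–Lam enol esterification). Coupling of a pinacol alkenylboronate with an unsaturated acid on a substrate bearing a free allylic alcohol and a 1,4-diketone may be slow or give protodeboronation. The fallback sets out from 29 and comes back at 32, leaving out the boronate. Iodoalkene 29 is coupled directly with the caesium salt of 31 under copper iodide CuI (10 mol%) and trans-N,N'-dimethylcyclohexane-1,2-diamine in toluene at 80 °C. This Ullmann-type O-vinylation of a carboxylate is established for enol lactones and keeps the alkene geometry; no new compound is made on the way.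

Further compounds
F1 | step 8 | (2R)-6-[(4S)-2,2,5,5-tetramethyl-1,3-dioxolan-4-yl]hex-3-yn-2-ol | C[C@@H](O)C#CCC[C@H](OC1(C)C)C(C)(C)O1
F2 | step 8 | (2R,3Z)-4-iodo-6-[(4S)-2,2,5,5-tetramethyl-1,3-dioxolan-4-yl]hex-3-en-2-ol | C[C@@H](O)/C=C(\I)CC[C@H](OC1(C)C)C(C)(C)O1
F3 | step 8 | (2R,3E)-4-methyl-6-[(4S)-2,2,5,5-tetramethyl-1,3-dioxolan-4-yl]hex-3-en-2-ol | C[C@@H](O)/C=C(\C)CC[C@H](OC1(C)C)C(C)(C)O1
F4 | step 8 | (2R,3E)-4-methyl-6-(Diox)hex-3-en-2-yl 4-[methoxy(methyl)amino]-4-oxobutanoate | C[C@@H](OC(=O)CCC(=O)N(C)OC)/C=C(\C)CC[C@H](OC1(C)C)C(C)(C)O1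
F5 | step 8 | E-tert-butyldimethylsilyl ketene acetal of F4 (amide chain trans to OSi) | C[C@@H](O/C(O[Si](C)(C)C(C)(C)C)=C\CC(=O)N(C)OC)/C=C(\C)CC[C@H](OC1(C)C)C(C)(C)O1
F6 | step 14 | (3S,4S,5E)-3-(dimethoxymethyl)-N-methoxy-N,4-dimethyl-4-[2-(Diox)ethyl]hept-5-enamide | C/C=C/[C@](C)(CC[C@H](OC1(C)C)C(C)(C)O1)[C@H](CC(=O)N(C)OC)C(OC)OC
F7 | step 14 | (3S,4S,5E)-3-(dimethoxymethyl)-N-methoxy-2-(2-methoxyprop-2-en-1-yl)-N,4-dimethyl-4-[2-(Diox)ethyl]hept-5-enamide (C2 epimers) | C/C=C/[C@](C)(CC[C@H](OC1(C)C)C(C)(C)O1)[C@H](C(CC(=C)OC)C(=O)N(C)OC)C(OC)OC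
F8 | step 14 | (6S,7S,8E)-6-(dimethoxymethyl)-7-methyl-5-(2-oxopropyl)-7-[2-(Diox)ethyl]deca-1,8-dien-4-one (C5 epimers) | C/C=C/[C@](C)(CC[C@H](OC1(C)C)C(C)(C)O1)[C@H](C(CC(C)=O)C(=O)CC=C)C(OC)OC
F9 | step 14 | (5S,6S)-6-(dimethoxymethyl)-5-methyl-7-(2-oxopropyl)-5-[2-(Diox)ethyl]cyclohept-3-en-1-one (C7 epimers) | CC(=O)CC1C(=O)CC=C[C@](C)(CC[C@H](OC2(C)C)C(C)(C)O2)[C@H]1C(OC)OC
F10 | step 14 | (1S,2S)-2-methyl-6-oxo-7-(2-oxopropyl)-2-[2-(Diox)ethyl]cyclohept-3-ene-1-carbaldehyde (C7 epimers) | CC(=O)CC1C(=O)CC=C[C@](C)(CC[C@H](OC2(C)C)C(C)(C)O2)[C@H]1C=O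
F0 | step 17 | none | none
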